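(The runs are simulated for an exercise; scatter was added.)

**Early readings.** At the first reading of the eta run, 1.00 min, side product stood at 0.3% against 42.6% of target, with 20.3% of the charge still substrate. I wanted to know what the flasks below would hold once that early traffic was over.

| flask | substrate | coupling partner | remark | time |
|---|---|---|---|---|
| eta | 0.20 M | 0.91 equiv | run made earlier |  |
| delta | 0.20 M | 1.4 equiv | run made earlier |  |
| autumn | 0.20 M | 1.10 equiv |  | 25 min |
| spring | 0.20 M | 2.10 equiv |  | 25 min |

| run | time / min | target / % | intermediate C / % | side product / % | substrate / % | intermediate B / % |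
|---|---|---|---|---|---|---|
| eta | 1.00 | 42.6 | 0 | 0.3 | 20.3 | 18.6 |
| eta | 2.50 | 57.2 | 2.3 | 5.3 | 3.4 | 23.5 |
| eta | 5.00 | 61.8 | 8.3 | 7.8 | 0.7 | 25.3 |
| eta | 12.0 | 63.0 | 13.5 | 8.0 | 0 | 14.9 |
| delta | 1.50 | 49.8 | 2.2 | 6.8 | 8.1 | 19.0 |
| delta | 4.00 | 57.8 | 7.0 | 11.9 | 1.7 | 20.1 |
| delta | 8.00 | 59.2 | 12.9 | 10.7 | 1.8 | 14.6 |
| delta | 12.0 | 58.8 | 17.3 | 10.9 | 0 | 12.0 |

(standard deviation of a reading: 1 percentage point)

- steps thought possible: substrate -> target; substrate + coupling partner <-> intermediate A; substrate -> intermediate B; coupling partner + intermediate B <-> intermediate C; intermediate A -> side product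

- which of these there is most of at the end, counted by the substrate in it, autumn (side product / intermediate B / intermediate C / target)
- which of these there is most of at the end, counted by the substrate in it, spring (side product / intermediate B / intermediate C / target)
- the largest of these amounts at the end, in percent of the substrate charged, autumn
- the largest of these amounts at the end, in percent of the substrate charged, spring

**Bench rule.** I kept two ratios from the last readings. The share is target over target plus intermediates B and C: 0.689 in eta, 0.667 in delta, mean 0.678. The leak number, side product per target per equivalent of coupling partner charged, a selectivity factor, read 0.140 in eta and 0.132 in delta, mean 0.136.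

**Its border.** Side product over target in eta read 0.00704 at 1.00 min, 0.126 at 5.00 min and 0.127 at 12.0 min. So the rule does not hold at the first reading of that run, and the ratio reads level from 5.00 min to 12.0 min. The new flasks are read at 25 min.

**My reckoning.** Target is the share of what side product leaves, and side product is the leak number times equivalents times target. I started from no side product, at 67.8%, and put each answer back. Autumn went to 61.0%, then 61.7%. Spring went to 54.7%, then 57.2%.

**The forecast.** It named target for autumn and target for spring, at 61.5% and 57.5%, holding that the “remaining material splits with target” at a steady ratio. My spring figure lay 0.30 percentage points lower, and a single reading scatters by 1 point.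

**The flasks.** Target led in autumn at 61.6% and in spring at 56.4%, with side product at 9.71% and 17.2%.

    substrate → target (k = 0.0150 s⁻¹)
    substrate + coupling partner ⇌ intermediate A (K = 3.20 L mol⁻¹, k = 0.0480 L mol⁻¹ s⁻¹)
    substrate → intermediate B (k = 0.00700 s⁻¹)
    coupling partner + intermediate B ⇌ intermediate C (K = 100 L mol⁻¹, k = 0.00610 L mol⁻¹ s⁻¹)
    intermediate A → side product (k = 0.00510 s⁻¹)

In spring at 0.548 min, intermediate A fell back 2.9 times as fast as it went on, and its half-life by the step to side product was 2.3 min; substrate in spring stood at 0.00678% at 12.5 min. The spring leak number read 0.145. For the same flask as spring but with 8.40 equiv of coupling partner, my mean leak number, put back until the figure stood still, gives 38.2% of target, and that flask held 36.4%.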